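## Retrosynthetic overview

1. The strategy rests on ring B. Its atoms C5, C6, C7=C8 (with methyl C17), C9 and C10 are the carbocycle of (R)-carvone. The isopropenyl group of carvone is C4 together with the geminal methyls C18 and C19, so C5 is bought, not made.
2. Ester and diol come from a C15 acid acetonide. The Δ7 olefin and C9–H come from an 8-en-7-one by reductive enolate triflation and C–O hydrogenolysis. C9–C11 comes from a C11–C16 alkyllithium plus the C9 enone, followed by 1,3-oxidative transposition.
3. The 2α,3α-diol comes from α-face dihydroxylation of a Δ2 olefin. That olefin is placed through a C1 ketone, whose oxygen is then removed by radical deoxygenation.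
4. Ring B is present from the start and ring A is closed second. The C3–C4 bond forms by hydrogen-atom-transfer radical 6-endo cyclisation of 6-acryloyl-6-methylcarvone.
5. That precursor comes from carvone by α′-methylation (C20), aldol addition to acrolein (C1–C3) anti to the isopropenyl group, and oxidation. The side chain comes from methyl hydrogen (R)-3-methylglutarate, whose acid carbon becomes C15.

Key step: step 4

Remark: labdane numbering (C1–C20) is used for all bicyclic compounds and the side chain, and α is the face opposite the C10 methyl. The C6 epimers of 6-methylcarvone and the carbinol epimers of the aldol adduct are carried as mixtures, because both centres are flattened in the following step.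

## Route

Step 1
Reactants: 1 (R)-(−)-carvone; 2 iodomethane
Product: 4 (5R)-6-methylcarvone (C6 epimers; trans isomer major), via lithium dienolate 3 (not isolated)
Conditions: LiN(i-Pr)2, THF, −78 °C; MeI, −78 → 0 °C
Reagents that add atoms: 2 iodomethane, CI
Why: Kinetic α′-deprotonation gives the cross-conjugated enolate, whose SN2 alkylation installs C20; the new centre needs no control because step 2 flattens it again.

Step 2
Reactants: 4 (5R)-6-methylcarvone; 5 acrolein
Product: 7 6-(1-hydroxyprop-2-enyl)-6-methylcarvone (hydroxyallyl group trans to isopropenyl; carbinol epimers), via lithium enolate 6 (not isolated)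
Conditions: LiN(i-Pr)2, THF, −78 → −20 °C; acrolein, −78 °C; AcOH, −78 °C
Reagents that add atoms: 5 acrolein, C=CC=O
Why: Directed aldol addition (1,2-addition of a lithium enolate to an enal): in the tetrasubstituted enolate the isopropenyl group turns pseudoaxial to escape allylic strain with the C10 methyl and screens its own face, so acrolein bonds to C10 from the other face and sets the quaternary centre with C1 trans and C20 cis to the isopropenyl group, while the cold acidic quench forestalls retro-aldol cleavage.

Step 3
Reactants: 7 aldol adduct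
Product: 8 6-acryloyl-6-methylcarvone (acryloyl trans to isopropenyl)
Conditions: Dess–Martin periodinane, CH2Cl2, 0 °C → rt
Reagents that add atoms: none
Why: Dess–Martin oxidation of the secondary allylic alcohol runs without base or nucleophile, so the non-enolisable 1,3-diketone should form without retro-aldol or retro-Claisen cleavage and without Michael addition to the new vinyl ketone; the carbinol centre disappears.

Step 4
Reactants: 8 6-acryloyl-6-methylcarvone
Product: 9 trans-4,4,8,10-tetramethyl-Δ7-octalin-1,9-dione (5α-H; 10β-CH3)
Conditions: Fe(acac)3 (0.3 equiv), PhSiH3 (2.5 equiv), EtOH (0.02 M, degassed), 60 °C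
Reagents that add atoms: none
Why: Fe(acac)3 and PhSiH3 in ethanol generate an iron hydride that passes a hydrogen atom to the CH2 terminus of the isopropenyl group; the tertiary C4 radical, already bearing C18 and C19, adds to C3, the unsubstituted end of the vinyl ketone, and the C2 α-keto radical is reduced by divalent iron to the enolate and protonated by ethanol. The closest known reaction type is the iron-catalysed hydrogen-atom-transfer reductive olefin coupling (a Giese addition started from an olefin), which is established in intramolecular form for building quaternary carbons. Ring A closes in the 6-endo-trig mode, since the 5-exo alternative would join the nucleophilic radical to the α-carbon C2 and leave a primary radical, which is disfavoured on polar, steric and thermodynamic grounds. No stereocentre is created (C4 becomes a gem-dimethyl carbon, C2 and C3 are methylenes), and the trans ring fusion is inherited from C5 and C10, whose C4 and C1 arms are trans and both equatorial in the reactive half-chair. The step needs hydrogen-atom transfer to one olefin out of three: the electron-neutral 1,1-disubstituted isopropenyl group is the best acceptor, both enone olefins are electron-poor, and the C4 radical cannot reach the ring enone because only a four-membered ring would result. High dilution suppresses intermolecular addition to the vinyl ketone.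

Step 5
Reactants: 9 trans-1,9-dione
Product: 11 trans-4,4,8,10-tetramethyloctalin-2,7-diene-1,9-dione (bis-enone), via C1 lithium enolate 10 (not isolated)
Conditions: LiN(i-Pr)2 (1.1 equiv), THF, −78 °C; PhS(Cl)=N-t-Bu, −78 °C
Reagents that add atoms: none
Why: Mukaiyama dehydrogenation: C2 is the only hydrogen-bearing α-position of the C1 ketone (C10 is quaternary), kinetic deprotonation there outruns γ-deprotonation of the hindered enone at C6, and the sulfur adduct of the enolate undergoes syn elimination already at −78 °C.

Step 6
Reactants: 11 bis-enone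
Product: 12 1β-hydroxy-4,4,8,10-tetramethyloctalin-2,7-dien-9-one
Conditions: CeCl3·7H2O (1.2 equiv), NaBH4 (0.5 equiv, in portions), MeOH–CH2Cl2, −78 °C
Reagents that add atoms: none
Why: Luche 1,2-reduction: the C1 carbonyl has an unsubstituted sp2 neighbour (C2–H) and belongs to the less donor-substituted enone, whereas C9 is wedged between C10 and the methyl-bearing C8, so limiting hydride should take C1 first; hydride enters from the α face, anti to axial C20, to give the 1β alcohol, a centre that step 10 erases.

Step 7
Reactants: 12 1β-hydroxy dienone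
Product: 13 1β,2α,3α-trihydroxy-4,4,8,10-tetramethyl-Δ7-octalin-9-one
Conditions: OsO4 (5 mol %), N-methylmorpholine N-oxide, acetone–H2O, rt
Reagents that add atoms: OsO4, O=[Os](=O)(=O)=O (catalytic carrier of both oxygen atoms); N-methylmorpholine N-oxide, C[N+]1([O-])CCOCC1; water, O
Why: Upjohn dihydroxylation (suprafacial addition of OsO4): only the non-conjugated Δ2 olefin reacts because Δ7 is deactivated by C9=O, and the reagent comes from the α face because the β face is closed by the axial methyls C19 and C20 and α is also anti to the 1β-hydroxyl, which sets 2α-OH and 3α-OH together.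

Step 8
Reactants: 13 triol
Product: 14 1β-hydroxy-2α,3α-(isopropylidenedioxy)-4,4,8,10-tetramethyl-Δ7-octalin-9-one
Conditions: Me2C(OMe)2, PPTS (cat.), CH2Cl2, rt
Reagents that add atoms: 2,2-dimethoxypropane, COC(C)(C)OC
Why: Acid-catalysed transketalisation under equilibrating conditions: the cis 2α,3α pair closes an unstrained dioxolane, whereas the trans-diequatorial 1β,2α pair would need a strained trans-fused one, so the C1 hydroxyl stays free.

Step 9
Reactants: 14 acetonide alcohol
Product: 15 1β-O-(phenoxythiocarbonyl) derivative of 14
Conditions: PhOC(S)Cl, pyridine, DMAP (cat.), CH2Cl2, 0 °C → rt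
Reagents that add atoms: O-phenyl chlorothionoformate, S=C(Cl)Oc1ccccc1
Why: O-Acylation with a chlorothionoformate under weakly basic conditions (first half of the Barton–McCombie sequence); avoiding alkoxide formation keeps the β-hydroxy ketone unit C1–C10–C9 from retro-aldol cleavage.

Step 10
Reactants: 15 thionocarbonate
Product: 16 2α,3α-(isopropylidenedioxy)-4,4,8,10-tetramethyl-Δ7-octalin-9-one
Conditions: Bu3SnH, AIBN (cat.), toluene, 90 °C
Reagents that add atoms: none
Why: Barton–McCombie deoxygenation: the stannyl radical adds to C=S and the released secondary C1 radical is quenched by Bu3SnH; in the rigid trans-decalin the equatorial C10–C9 and C2–O bonds lie in the nodal plane of the C1 radical orbital, so 1,2-acyl shift and β-scission should not compete, and the hindered enone is a far poorer stannyl-radical acceptor than the thiocarbonyl group.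

Step 11
Reactants: 17 methyl hydrogen (R)-3-methylglutarate
Product: 18 methyl (R)-5-hydroxy-3-methylpentanoate
Conditions: BH3·SMe2, THF, 0 °C → rt; MeOH
Reagents that add atoms: none
Why: Chemoselective borane reduction of a carboxylic acid beside an ester (via the acyloxyborane); the acid carbon becomes C15, the stereocentre C13 is untouched, and the product is silylated at once to forestall lactonisation.

Step 12
Reactants: 18 hydroxy ester
Product: 19 methyl (R)-5-(tert-butyldimethylsilyloxy)-3-methylpentanoate
Conditions: TBSCl, imidazole, CH2Cl2, 0 °C → rt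
Reagents that add atoms: tert-butyldimethylsilyl chloride, CC(C)(C)[Si](C)(C)Cl
Why: Imidazole-promoted silylation of a primary alcohol; the TBS ether tolerates LiAlH4, t-BuLi, chromate oxidation and Li/NH3.

Step 13
Reactants: 19 silyloxy ester
Product: 20 (S)-5-(tert-butyldimethylsilyloxy)-3-methylpentan-1-ol
Conditions: LiAlH4, Et2O, 0 °C; H2O work-up
Reagents that add atoms: none
Why: Hydride reduction of the ester to the primary alcohol whose carbon becomes C11; no stereocentre is affected (the descriptor changes only through priorities).

Step 14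
Reactants: 20 alcohol
Product: 21 (R)-tert-butyl[(5-iodo-3-methylpentyl)oxy]dimethylsilane
Conditions: I2, PPh3, imidazole, CH2Cl2, 0 °C
Reagents that add atoms: iodine, [I][I]
Why: Appel-type iodination (SN2 displacement of the alkoxyphosphonium ion by iodide) at a primary carbon remote from C13.

Step 15
Reactants: 16 bicyclic enone; 21 iodide
Product: 23 (13S)-15-(tert-butyldimethylsilyloxy)-2α,3α-(isopropylidenedioxy)labd-7-en-9β-ol, via alkyllithium 22 (not isolated)
Conditions: 21, t-BuLi (2.0 equiv), Et2O–pentane, −78 °C; 16, Et2O, −78 → 0 °C; H2O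
Reagents that add atoms: none
Why: Lithium–iodine exchange followed by 1,2-addition of the primary alkyllithium to the enone carbonyl forms C9–C11; C10 is quaternary so no α-deprotonation is possible, C1 no longer carries a carbonyl that could trigger retro-Claisen cleavage, and attack from the α face (anti to C20) should give the 9β-alcohol, whose configuration is erased in step 16.

Step 16
Reactants: 23 tertiary allylic alcohol
Product: 24 (13S)-15-(tert-butyldimethylsilyloxy)-2α,3α-(isopropylidenedioxy)labd-8-en-7-one
Conditions: pyridinium chlorochromate (C5H5NH[CrO3Cl]), 4 Å MS, CH2Cl2, rt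
Reagents that add atoms: pyridinium chlorochromate, [O-][Cr](=O)(=O)Cl.c1cc[nH+]cc1 (supplies the C7 oxygen; the C9 oxygen leaves with chromium)
Why: Babler–Dauben oxidative transposition: the tertiary chromate ester undergoes a [3,3]-shift to the unhindered C7 and is oxidised there, which moves oxygen from C9 to C7 and the olefin to C8=C9.

Step 17
Reactants: 24 tetrasubstituted enone
Product: 26 (13S)-15-(tert-butyldimethylsilyloxy)-2α,3α-(isopropylidenedioxy)labd-7-en-7-yl triflate (9α-H), via C7 lithium enolate 25 (not isolated)
Conditions: Li, NH3(l)–THF, t-BuOH (1.0 equiv), −78 °C; evaporate NH3; PhNTf2, THF, 0 °C → rt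
Reagents that add atoms: N-phenylbis(trifluoromethanesulfonimide), O=S(=O)(N(c1ccccc1)S(=O)(=O)C(F)(F)F)C(F)(F)F
Why: Dissolving-metal reduction of the enone with regiospecific trapping of the resulting enolate as its triflate: the β-carbon C9 is protonated axially on the α face, anti to axial C20, which leaves the side chain equatorial (9β) and sets C9, while the enolate oxygen fixes the double bond between C7 and C8.

Step 18
Reactants: 26 enol triflate
Product: 27 (13S)-15-(tert-butyldimethylsilyloxy)-2α,3α-(isopropylidenedioxy)labd-7-ene
Conditions: Pd(OAc)2 (cat.), PPh3, HCO2H, Et3N, DMF, 60 °C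
Reagents that add atoms: none
Why: Palladium-catalysed formate reduction of an enol triflate (oxidative addition of zerovalent palladium; decarboxylation of the formate complex to a palladium hydride; reductive elimination) replaces C7–OTf by C7–H without moving the olefin or touching C9.

Step 19
Reactants: 27 silyl ether
Product: 28 (13S)-2α,3α-(isopropylidenedioxy)labd-7-en-15-ol
Conditions: Bu4NF, THF, rt
Reagents that add atoms: none
Why: Fluoride-induced cleavage of the Si–O bond; acetonide and olefin are inert.

Step 20
Reactants: 28 primary alcohol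
Product: 29 (13S)-2α,3α-(isopropylidenedioxy)labd-7-en-15-oic acid
Conditions: TEMPO (cat.), PhI(OAc)2, MeCN–H2O, rt
Reagents that add atoms: water, O
Why: Oxoammonium-mediated oxidation takes the primary alcohol through the aldehyde hydrate to the acid and leaves the trisubstituted olefin, the acetonide and the β-stereocentre C13 alone.

Step 21
Reactants: 29 acid acetonide
Product: 30 methyl (2R,3S,5R,9S,10R,13S)-2α,3α-dihydroxylabd-7-en-15-oate (CNP0574074.1)
Conditions: HCl (0.5 M in MeOH), 0 °C → rt
Reagents that add atoms: methanol, CO
Why: Fischer esterification and acid-catalysed acetonide cleavage proceed together in dilute methanolic HCl, the water formed in the first serving the second; the conditions are too mild to shift the Δ7 olefin to the tetrasubstituted position and no stereocentre is involved.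

## Compound list

1 | (R)-(−)-carvone | CC1=CC[C@H](CC1=O)C(C)=C | starting material
2 | iodomethane | CI | starting material
3 | lithium cross-conjugated dienolate of carvone | CC1=CC[C@H](C=C1O[Li])C(C)=C | intermediate
4 | (5R)-6-methylcarvone, C6 epimers | O=C1C(C)=CC[C@@H](C(C)=C)C1C | intermediate
5 | acrolein | C=CC=O | starting material
6 | lithium enolate of 6-methylcarvone | CC1=CC[C@@H](C(C)=C)C(C)=C1O[Li] | intermediate
7 | 6-(1-hydroxyprop-2-enyl)-6-methylcarvone, carbinol epimers | O=C1C(C)=CC[C@@H](C(C)=C)[C@]1(C)C(O)C=C | intermediate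
8 | 6-acryloyl-6-methylcarvone (acryloyl trans to isopropenyl) | O=C1C(C)=CC[C@@H](C(C)=C)[C@]1(C)C(=O)C=C | intermediate
9 | trans-4,4,8,10-tetramethyl-Δ7-octalin-1,9-dione | O=C1C(C)=CC[C@H]2C(C)(C)CCC(=O)[C@]12C | intermediate
10 | C1(2) lithium enolate of 9 | O=C1C(C)=CC[C@H]2C(C)(C)CC=C(O[Li])[C@]12C | intermediate
11 | trans-4,4,8,10-tetramethyloctalin-2,7-diene-1,9-dione | O=C1C(C)=CC[C@H]2C(C)(C)C=CC(=O)[C@]12C | intermediate
12 | 1β-hydroxy-2,7-dien-9-one | O=C1C(C)=CC[C@H]2C(C)(C)C=C[C@@H](O)[C@]12C | intermediate
13 | 1β,2α,3α-trihydroxy-7-en-9-one | O=C1C(C)=CC[C@H]2C(C)(C)[C@H](O)[C@H](O)[C@@H](O)[C@]12C | intermediate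
14 | 1β-hydroxy-2α,3α-acetonide | O=C1C(C)=CC[C@H]2C(C)(C)[C@H](O3)[C@H](OC3(C)C)[C@@H](O)[C@]12C | intermediate
15 | 1β-O-phenoxythiocarbonyl 2α,3α-acetonide | O=C1C(C)=CC[C@H]2C(C)(C)[C@H](O3)[C@H](OC3(C)C)[C@@H](OC(=S)Oc4ccccc4)[C@]12C | intermediate
16 | 2α,3α-(isopropylidenedioxy)-4,4,8,10-tetramethyl-Δ7-octalin-9-one | O=C1C(C)=CC[C@H]2C(C)(C)[C@H](O3)[C@H](OC3(C)C)C[C@]12C | intermediate
17 | methyl hydrogen (R)-3-methylglutarate | COC(=O)C[C@H](C)CC(=O)O | starting material
18 | methyl (R)-5-hydroxy-3-methylpentanoate | COC(=O)C[C@H](C)CCO | intermediate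
19 | methyl (R)-5-(TBS-oxy)-3-methylpentanoate | COC(=O)C[C@H](C)CCO[Si](C)(C)C(C)(C)C | intermediate
20 | (S)-5-(TBS-oxy)-3-methylpentan-1-ol | OCC[C@H](C)CCO[Si](C)(C)C(C)(C)C | intermediate
21 | (R)-5-(TBS-oxy)-1-iodo-3-methylpentane | ICC[C@H](C)CCO[Si](C)(C)C(C)(C)C | intermediate
22 | 5-(TBS-oxy)-3-methylpentyllithium (configuration as in 21) | [Li]CC[C@H](C)CCO[Si](C)(C)C(C)(C)C | intermediate
23 | 15-(TBS-oxy)-2α,3α-(isopropylidenedioxy)labd-7-en-9β-ol | CC(C)(C)[Si](C)(C)OCC[C@@H](C)CC[C@]1(O)C(C)=CC[C@H]2C(C)(C)[C@H](O3)[C@H](OC3(C)C)C[C@]12C | intermediate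
24 | 15-(TBS-oxy)-2α,3α-(isopropylidenedioxy)labd-8-en-7-one | CC(C)(C)[Si](C)(C)OCC[C@@H](C)CCC1=C(C)C(=O)C[C@H]2C(C)(C)[C@H](O3)[C@H](OC3(C)C)C[C@]12C | intermediate
25 | C7(8) lithium enolate, 9α-H | CC(C)(C)[Si](C)(C)OCC[C@@H](C)CC[C@H]1C(C)=C(O[Li])C[C@H]2C(C)(C)[C@H](O3)[C@H](OC3(C)C)C[C@]12C | intermediate
26 | labd-7-en-7-yl triflate | CC(C)(C)[Si](C)(C)OCC[C@@H](C)CC[C@H]1C(C)=C(OS(=O)(=O)C(F)(F)F)C[C@H]2C(C)(C)[C@H](O3)[C@H](OC3(C)C)C[C@]12C | intermediate
27 | 15-(TBS-oxy)-2α,3α-(isopropylidenedioxy)labd-7-ene | CC(C)(C)[Si](C)(C)OCC[C@@H](C)CC[C@H]1C(C)=CC[C@H]2C(C)(C)[C@H](O3)[C@H](OC3(C)C)C[C@]12C | intermediate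
28 | 2α,3α-(isopropylidenedioxy)labd-7-en-15-ol | OCC[C@@H](C)CC[C@H]1C(C)=CC[C@H]2C(C)(C)[C@H](O3)[C@H](OC3(C)C)C[C@]12C | intermediate
29 | 2α,3α-(isopropylidenedioxy)labd-7-en-15-oic acid | OC(=O)C[C@@H](C)CC[C@H]1C(C)=CC[C@H]2C(C)(C)[C@H](O3)[C@H](OC3(C)C)C[C@]12C | intermediate
30 | methyl (13S)-2α,3α-dihydroxylabd-7-en-15-oate | COC(=O)C[C@@H](C)CC[C@H]1C(C)=CC[C@H]2C(C)(C)[C@H](O)[C@H](O)C[C@]12C | target

## Step count and risks

Total steps: 21. The longest linear sequence is 17 steps (steps 1–10 and 15–21 from (R)-carvone). The side chain takes steps 11–14 and joins in step 15.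

**Step 4 (key cyclisation).** Hydrogen-atom transfer to the vinyl ketone, its simple reduction or its oligomerisation may compete with radical generation at the isopropenyl group. The C4 radical may also be quenched before it cyclises.

- The fallback makes the same radical by halogen abstraction and sets out from 8.
- HBr in AcOH–CH2Cl2 at 0 °C should add in the Markovnikov sense to the isopropenyl group and in the conjugate sense to the vinyl ketone. This gives the dibromide 6-(3-bromopropanoyl)-5-(2-bromopropan-2-yl)-2,6-dimethylcyclohex-2-enone F1.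
- Et3N at 0 °C removes HBr only from the β-bromo ketone (E1cB). This gives the tertiary bromide 6-acryloyl-5-(2-bromopropan-2-yl)-2,6-dimethylcyclohex-2-enone F2.
- Slow addition of Bu3SnH with AIBN in toluene at 80 °C then effects a tin-hydride Giese cyclisation in the same 6-endo mode. The fallback comes back to the route at 9.

**Step 6 (reduction of one of two enone carbonyls).** Discrimination between C1 and C9 may be insufficient, leading to over-reduction or reduction at C9.

- The fallback moves the selectivity to a saturated ketone against an enone. It sets out from 9 through enolate 10.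
- PhSeCl at −78 °C should give the selenide 2α-(phenylselanyl)-4,4,8,10-tetramethyl-Δ7-octalin-1,9-dione F3.
- NaBH4 in MeOH at 0 °C reduces only the saturated, α-heteroatom-activated C1 carbonyl, the selectivity known from the Wieland–Miescher ketone. This gives the hydroxy selenide 1β-hydroxy-2α-(phenylselanyl)-4,4,8,10-tetramethyl-Δ7-octalin-9-one F4.
- H2O2 with pyridine in CH2Cl2 oxidises selenium, and the selenoxide eliminates away from the carbinol carbon towards C3. The fallback comes back to the route at 12.

**Step 17 (reductive triflation).** The enolate may equilibrate towards C6 while ammonia is removed. Triflation of the hindered tetrasubstituted enolate may be slow, or protonation at C9 may show imperfect facial selectivity.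

- The fallback separates reduction from olefin formation and sets out from 24.
- Li/NH3 followed by an NH4Cl quench should give the thermodynamically favoured saturated ketone 15-(TBS-oxy)-2α,3α-(isopropylidenedioxy)-8α-methyl-9α-H-labdan-7-one F5, with both ring B substituents equatorial.
- LiBH(s-Bu)3 in THF at −78 °C delivers hydride equatorially to give the axial alcohol 15-(TBS-oxy)-2α,3α-(isopropylidenedioxy)labdan-7α-ol F6.
- POCl3 in pyridine then effects anti-periplanar E2 loss of the axial leaving group with the axial 8β-H, in the Zaitsev direction. The fallback comes back to the route at 27.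

Further compounds
F1 | step 4 | 6-(3-bromopropanoyl)-5-(2-bromopropan-2-yl)-2,6-dimethylcyclohex-2-enone | O=C1C(C)=CC[C@@H](C(C)(C)Br)[C@]1(C)C(=O)CCBr
F2 | step 4 | 6-acryloyl-5-(2-bromopropan-2-yl)-2,6-dimethylcyclohex-2-enone | O=C1C(C)=CC[C@@H](C(C)(C)Br)[C@]1(C)C(=O)C=C
F3 | step 6 | 2α-(phenylselanyl)-4,4,8,10-tetramethyl-Δ7-octalin-1,9-dione | O=C1C(C)=CC[C@H]2C(C)(C)C[C@H]([Se]c3ccccc3)C(=O)[C@]12C
F4 | step 6 | 1β-hydroxy-2α-(phenylselanyl)-4,4,8,10-tetramethyl-Δ7-octalin-9-one | O=C1C(C)=CC[C@H]2C(C)(C)C[C@H]([Se]c3ccccc3)[C@@H](O)[C@]12C
F5 | step 17 | 15-(TBS-oxy)-2α,3α-(isopropylidenedioxy)-8α-methyl-9α-H-labdan-7-one | CC(C)(C)[Si](C)(C)OCC[C@@H](C)CC[C@H]1[C@H](C)C(=O)C[C@H]2C(C)(C)[C@H](O3)[C@H](OC3(C)C)C[C@]12C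
F6 | step 17 | 15-(TBS-oxy)-2α,3α-(isopropylidenedioxy)labdan-7α-ol | CC(C)(C)[Si](C)(C)OCC[C@@H](C)CC[C@H]1[C@H](C)[C@H](O)C[C@H]2C(C)(C)[C@H](O3)[C@H](OC3(C)C)C[C@]12C
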